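**Plan**
- Retrosynthetic cuts, in order: the phenol is masked as its methyl ether; ring bonds C2–C3 and C4–C5 of the benzene ring (C1 = carbon bearing the CH2CH2O arm, C4 = oxygenated carbon); the ester C–O bond; the bond between the heterocycle and its two-carbon arm; and C16–C17 of the C40 chain.
- Enabling feature: the para-disubstituted benzene ring. C1, C2, C5 and C6 map onto C5, C6, C3 and C4 of a 5-substituted 2-pyrone; C3 and the oxygenated C4 map onto the CH2 and the acetal carbon of 1,1-dimethoxyethene.
- Forward: the C40 acid is joined from C24 and C16 halves by a copper-catalysed Grignard coupling; the pyrone receives its arm by Stille vinylation and hydroboration–oxidation; the two are esterified.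
- The benzene ring, the only ring made, arises last from the pyrone by cycloaddition, loss of CO2 and loss of methanol; demethylation then gives the phenol.
- Stereochemistry: the target has no stereocentre; the two bridgehead centres of the transient cycloadduct disappear on aromatisation.

Key step: step 5

Assumption: 1-bromotetracosane, 16-bromohexadecanoic acid, 5-bromo-2H-pyran-2-one, tributyl(vinyl)stannane and 1,1-dimethoxyethene are taken as purchasable; the ketene acetal is distilled from K2CO3 before use because traces of acid polymerise it.

**Step 1**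
Reactants: 1 1-bromotetracosane; 2 16-bromohexadecanoic acid
Product: 5 tetracontanoic acid, via tetracosylmagnesium bromide 3 (not isolated), via chloromagnesium 16-bromohexadecanoate 4 (not isolated)
Conditions: 1, Mg, THF, 50 °C; separately 2, MeMgCl (1.0 equiv), THF, −20 °C; then combine, Li2CuCl4 (3 mol%), THF, −10 °C → rt; 1 M HCl work-up; recrystallisation from hot toluene
Reagents that add atoms: none
Why: A Kochi-type copper-catalysed alkyl–alkyl Grignard coupling should displace the primary bromide of 4 faster than the Grignard reagent adds to the carboxylate, which is protected as its magnesium salt by prior deprotonation, so the C16–C17 bond of the C40 acid forms in one operation.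

**Step 2**
Reactants: 6 5-bromo-2H-pyran-2-one; 7 tributyl(vinyl)stannane
Product: 8 5-ethenyl-2H-pyran-2-one
Conditions: Pd(PPh3)4 (5 mol%), BHT (trace), toluene, 100 °C
Reagents that add atoms: none
Why: In this Stille coupling zerovalent palladium inserts into the C5–Br bond of the electron-poor pyrone, the vinyl group is transferred from tin and reductive elimination follows, under neutral conditions that leave the lactone untouched.

**Step 3**
Reactants: 8 5-ethenyl-2H-pyran-2-one
Product: 10 5-(2-hydroxyethyl)-2H-pyran-2-one, via B-alkyl-9-BBN adduct 9 (not isolated)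
Conditions: 9-BBN (1.2 equiv), THF, 0 °C → rt; then 30% H2O2, pH 7 phosphate buffer, 0 °C → rt
Reagents that add atoms: hydrogen peroxide, OO
Why: Anti-Markovnikov hydroboration of the terminal vinyl group by the bulky dialkylborane is much faster than any reaction at the conjugated lactone or the ring double bonds, and oxidation of the C–B bond under buffered neutral peroxide avoids hydroxide opening of the pyrone.

**Step 4**
Reactants: 5 tetracontanoic acid; 10 5-(2-hydroxyethyl)-2H-pyran-2-one
Product: 12 2-(2-oxo-2H-pyran-5-yl)ethyl tetracontanoate, via tetracontanoyl chloride 11 (not isolated)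
Conditions: 5, (COCl)2, DMF (cat.), toluene, 60 °C, then evaporation; 10, pyridine, toluene/CH2Cl2, 40 °C
Reagents that add atoms: none
Why: Acid chloride formation followed by pyridine-mediated acylation of a primary alcohol is a standard esterification, warm toluene keeps the waxy C40 acyl component in solution, and the pyrone offers no competing nucleophile.

**Step 5**
Reactants: 12 2-(2-oxo-2H-pyran-5-yl)ethyl tetracontanoate; 13 1,1-dimethoxyethene
Product: 16 2-(4-methoxyphenyl)ethyl tetracontanoate, via bridged bicyclic lactone 14 (not isolated), via dimethoxycyclohexadiene 15 (not isolated)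
Conditions: 13 (5 equiv), toluene, 140 °C, base-washed sealed tube
Reagents that add atoms: none
Why: The electron-poor diene of 12 (C3=C4–C5=C6) and the electron-rich alkene 13 should combine in a concerted but asynchronous inverse-electron-demand Diels–Alder reaction, the nucleophilic CH2 terminus bonding first to C6 and the acetal carbon then closing onto C3 to give bridged lactone 14. Retro-[4+2] extrusion of CO2 from 14 gives diene 15, and loss of methanol across its CH2–C(OMe)2 bond aromatises it to 16; the closest known reaction type is the cycloaddition–decarboxylation of 2-pyrones with ketene acetals to alkoxyarenes, established for ester- and halogen-bearing pyrones. The benzene ring is closed by this intermolecular [4+2] cycloaddition, which forms two C–C bonds across the diene termini, and the six-membered carbocycle is unmasked when the lactone bridge leaves. No stereocentre survives, because the two bridgehead centres of racemic 14 are erased on aromatisation. The step needs regioselectivity, and the polarisation of the pyrone should secure it: C6 is the oxygen-bearing δ-terminus of the dienoate and the most electrophilic site, C3 becomes an ester-enolate-like carbon that captures the dialkoxy-stabilised cationic centre, and the small CH2 end sits next to the C5 arm, so the methoxy group ends para to the side chain. Since 12 has no activating group, about 140 °C should be needed, which the ester arm and the excess acetal tolerate.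

**Step 6**
Reactants: 16 2-(4-methoxyphenyl)ethyl tetracontanoate
Product: 18 2-(4-hydroxyphenyl)ethyl tetracontanoate (target), via aryloxydibromoborane 17 (not isolated)
Conditions: BBr3 (1 M in CH2Cl2, 2.5 equiv), dilute CH2Cl2, −40 → 0 °C; then ice-water
Reagents that add atoms: none
Why: In this Lewis-acid ether cleavage BBr3 coordinates the anisole oxygen and bromide removes the methyl group by SN2 attack, which at or below 0 °C should be faster than cleavage of the primary alkyl ester, and hydrolysis of the aryl borate on work-up frees the phenol.

**Compound list**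
1 | 1-bromotetracosane | CCCCCCCCCCCCCCCCCCCCCCCCBr | starting material
2 | 16-bromohexadecanoic acid | BrCCCCCCCCCCCCCCCC(=O)O | starting material
3 | tetracosylmagnesium bromide | CCCCCCCCCCCCCCCCCCCCCCCC[Mg]Br | intermediate (not isolated)
4 | chloromagnesium 16-bromohexadecanoate | BrCCCCCCCCCCCCCCCC(=O)O[Mg]Cl | intermediate (not isolated)
5 | tetracontanoic acid | CCCCCCCCCCCCCCCCCCCCCCCCCCCCCCCCCCCCCCCC(=O)O | intermediate
6 | 5-bromo-2H-pyran-2-one | O=c1ccc(Br)co1 | starting material
7 | tributyl(vinyl)stannane | C=C[Sn](CCCC)(CCCC)CCCC | starting material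
8 | 5-ethenyl-2H-pyran-2-one | C=Cc1ccc(=O)oc1 | intermediate
9 | 5-[2-(9-borabicyclo[3.3.1]nonan-9-yl)ethyl]-2H-pyran-2-one | O=c1ccc(CCB2C3CCCC2CCC3)co1 | intermediate (not isolated)
10 | 5-(2-hydroxyethyl)-2H-pyran-2-one | O=c1ccc(CCO)co1 | intermediate
11 | tetracontanoyl chloride | CCCCCCCCCCCCCCCCCCCCCCCCCCCCCCCCCCCCCCCC(=O)Cl | intermediate (not isolated)
12 | 2-(2-oxo-2H-pyran-5-yl)ethyl tetracontanoate | CCCCCCCCCCCCCCCCCCCCCCCCCCCCCCCCCCCCCCCC(=O)OCCc1ccc(=O)oc1 | intermediate
13 | 1,1-dimethoxyethene | C=C(OC)OC | starting material
14 | 2-(8,8-dimethoxy-3-oxo-2-oxabicyclo[2.2.2]oct-5-en-6-yl)ethyl tetracontanoate (racemic; the bicycle allows only one relative configuration of the bridgeheads) | CCCCCCCCCCCCCCCCCCCCCCCCCCCCCCCCCCCCCCCC(=O)OCCC1=CC2C(=O)OC1CC2(OC)OC | intermediate (not isolated)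
15 | 2-(4,4-dimethoxycyclohexa-1,5-dien-1-yl)ethyl tetracontanoate | CCCCCCCCCCCCCCCCCCCCCCCCCCCCCCCCCCCCCCCC(=O)OCCC1=CCC(OC)(OC)C=C1 | intermediate (not isolated)
16 | 2-(4-methoxyphenyl)ethyl tetracontanoate | CCCCCCCCCCCCCCCCCCCCCCCCCCCCCCCCCCCCCCCC(=O)OCCc1ccc(OC)cc1 | intermediate
17 | 2-[4-(dibromoboranyloxy)phenyl]ethyl tetracontanoate | CCCCCCCCCCCCCCCCCCCCCCCCCCCCCCCCCCCCCCCC(=O)OCCc1ccc(OB(Br)Br)cc1 | intermediate (not isolated)
18 | 2-(4-hydroxyphenyl)ethyl tetracontanoate | CCCCCCCCCCCCCCCCCCCCCCCCCCCCCCCCCCCCCCCC(=O)OCCc1ccc(O)cc1 | target

**Totals**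
Total step count: 6. Longest linear sequence: 5 steps (steps 2 to 6, from 6 to 18).

**Steps most likely to fail**

Step 5. The cycloaddition of the unactivated pyrone may be too slow, so that oligomerisation of the ketene acetal at the required temperature consumes the dienophile first. The fallback sets out from 12 and activates the diene. Electrophilic bromination at C3 (Br2, CH2Cl2, 0 °C, then Et3N) should give 2-(3-bromo-2-oxo-2H-pyran-5-yl)ethyl tetracontanoate F1. 3-Bromopyrones are markedly more reactive, ambiphilic dienes. F1 should therefore take up 13 at about 90–100 °C in the same orientation and lose CO2 and methanol in the same operation, giving 2-(3-bromo-4-methoxyphenyl)ethyl tetracontanoate F2. Hydrogenolysis of the aryl bromide (H2, Pd/C, Et3N, THF, 40 °C) comes back to the route at 16.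

Step 3. The pyrone ring may be opened by peroxide or hydroxide during the oxidation, or the lactone may be reduced by the borane in competition with the vinyl group. The fallback sets out from 6 and brings in the two-carbon arm at the aldehyde oxidation level, with no borane and no peroxide. Stille coupling with (Z)-tributyl(2-ethoxyethenyl)stannane (Pd(PPh3)4, toluene, 90 °C) should give 5-[(Z)-2-ethoxyethenyl]-2H-pyran-2-one F3. Hydrolysis of the enol ether (1 M HCl, THF, rt) should give (2-oxo-2H-pyran-5-yl)acetaldehyde F4. Aldehyde-selective reduction with NaBH(OAc)3 in THF comes back to the route at 10.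

Step 6. The alkyl ester may be cleaved alongside the methyl ether, or demethylation may stall because the waxy substrate leaves the cold solution. The fallback sets out from 12 and exchanges the phenol protecting group for one removed under neutral conditions. The cycloaddition of step 5 is run with 1,1-bis(benzyloxy)ethene F5, obtained from 2-bromo-1,1-bis(benzyloxy)ethane and KOtBu in THF. With loss of CO2 and benzyl alcohol this should give 2-[4-(benzyloxy)phenyl]ethyl tetracontanoate F6. Hydrogenolysis (H2, Pd/C, THF/EtOAc, 40 °C), which leaves the homobenzylic ester intact, comes back to the route at 18.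

**Further compounds**
F1 | step 5 | 2-(3-bromo-2-oxo-2H-pyran-5-yl)ethyl tetracontanoate | CCCCCCCCCCCCCCCCCCCCCCCCCCCCCCCCCCCCCCCC(=O)OCCc1cc(Br)c(=O)oc1
F2 | step 5 | 2-(3-bromo-4-methoxyphenyl)ethyl tetracontanoate | CCCCCCCCCCCCCCCCCCCCCCCCCCCCCCCCCCCCCCCC(=O)OCCc1ccc(OC)c(Br)c1
F3 | step 3 | 5-[(Z)-2-ethoxyethenyl]-2H-pyran-2-one | CCO/C=C\c1ccc(=O)oc1
F4 | step 3 | (2-oxo-2H-pyran-5-yl)acetaldehyde | O=CCc1ccc(=O)oc1
F5 | step 6 | 1,1-bis(benzyloxy)ethene | C=C(OCc1ccccc1)OCc1ccccc1
F6 | step 6 | 2-[4-(benzyloxy)phenyl]ethyl tetracontanoate | CCCCCCCCCCCCCCCCCCCCCCCCCCCCCCCCCCCCCCCC(=O)OCCc1ccc(OCc2ccccc2)cc1
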